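Labdane numbering is used. Ring B is cut at C5–C6 and C9–C10. Ring A enters as a C5 vinyllithium whose C5=C10 alkene is the two-atom partner. C6–C9 enter folded into a 3-ethoxycyclobutenone in which C6 and C9 are still joined by a strained bond. One operation (1,2-addition, 4π opening, 6π closure) forges C5–C6 and C9–C10 and builds ring B with the quaternary C10. It exploits the 1,3-relation of C6 to the exo-methylene carbon C8 in ring B, read as a masked 1,3-dicarbonyl, and the C4 stereocentre beside C5. C13 comes from (R)-linalool. Carbonyl transposition, methylenation and tigloylation finish the route.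

Key step: step 11

Remark: ring A = C1–C5/C10 and ring B = C5–C10. C17 is the exo-methylene carbon, C19 the axial CH2O on C4, C20 the methyl on C10. α is the face of 5-H and β the face of C19/C20. In step 7 the ligand antipode is assumed to be the one that delivers (R)-13.

Step 1
Reactants: 1 (R)-(−)-linalool
Product: 2 (3R)-3-(tert-butyldimethylsilyloxy)-3,7-dimethylocta-1,6-diene
Conditions: TBSOTf, 2,6-lutidine, CH2Cl2, 0 °C
Reagents that add atoms: tert-butyldimethylsilyl triflate, CC(C)(C)[Si](C)(C)OS(=O)(=O)C(F)(F)F
Why: Silyl triflate O-silylation should cap the hindered tertiary allylic alcohol under buffered, non-ionising conditions, so the chiral-pool C13 stereocentre is untouched.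

Step 2
Reactants: 2 silyl ether of linalool
Product: 4 (4R)-4-(tert-butyldimethylsilyloxy)-4-methylhex-5-enal, via secondary ozonide 3 (not isolated)
Conditions: O3 (1 equiv, dye indicator), CH2Cl2, −78 °C; then Me2S, −78 °C to rt
Reagents that add atoms: ozone, [O-][O+]=O
Why: In this chemoselective ozonolysis (Criegee mechanism) the electron-rich trisubstituted alkene should react far faster than the hindered monosubstituted vinyl group, and Me2S reduces the ozonide.

Step 3
Reactants: 4 aldehyde
Product: 5 (4R)-4-(tert-butyldimethylsilyloxy)-4-methylhex-5-enoic acid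
Conditions: NaClO2, NaH2PO4, 2-methyl-2-butene, t-BuOH/H2O, 0 °C to rt
Reagents that add atoms: sodium chlorite, [Na+].[O-]Cl=O
Why: The Pinnick oxidation converts the aldehyde to the acid at buffered pH, and the alkene scavenger protects the vinyl group from HOCl.

Step 4
Reactants: 5 acid
Product: 7 (5R)-1-diazo-5-(tert-butyldimethylsilyloxy)-5-methylhept-6-en-2-one, via mixed anhydride 6 (not isolated)
Conditions: ClCO2Et, Et3N, THF, −15 °C; then CH2N2, Et2O, 0 °C
Reagents that add atoms: diazomethane, C=[N+]=[N-]
Why: This is the acylation stage of the Arndt–Eistert sequence, and the mixed anhydride activates the acid without any HCl that could ionise the tertiary allylic silyl ether.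

Step 5
Reactants: 7 diazoketone; 8 ethoxyacetylene
Product: 10 3-ethoxy-4-[(3R)-3-(tert-butyldimethylsilyloxy)-3-methylpent-4-enyl]cyclobut-2-en-1-one (both ring C4 epimers), via alkylketene 9 (not isolated)
Conditions: hν (Pyrex, >300 nm), 8 (5 equiv), CH2Cl2, rt
Reagents that add atoms: none
Why: A photochemical Wolff rearrangement gives the alkylketene, which the electron-rich ynol ether should intercept in a regioselective ketene–alkyne [2+2] cycloaddition (ketene carbonyl carbon to the nucleophilic CH terminus); the new ring stereocentre forms as a mixture that step 11 erases.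

Step 6
Reactants: 11 2,6-dimethylcyclohexanone (isomer mixture)
Product: 12 2,6-dimethyl-1-(trimethylsilyloxy)cyclohexene (racemic)
Conditions: TMSOTf, Et3N, CH2Cl2, 0 °C
Reagents that add atoms: trimethylsilyl triflate, C[Si](C)(C)OS(=O)(=O)C(F)(F)F
Why: Soft enolisation with O-silylation applies here, and because both α-carbons are equivalent only one tetrasubstituted enol silane can form.

Step 7
Reactants: 12 enol silane
Product: 13 (2R)-2-(hydroxymethyl)-2,6-dimethylcyclohexanone (C6 epimers)
Conditions: aq. HCHO, Sc(OTf)3 (10 mol %), 6,6'-bis(1-hydroxy-2,2-dimethylpropyl)-2,2'-bipyridine (single enantiomer, 12 mol %), DME/H2O, −20 °C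
Reagents that add atoms: formaldehyde, C=O
Why: In this catalytic asymmetric Mukaiyama aldol hydroxymethylation the chiral scandium–bipyridine complex should select one face of the enol silane and set the quaternary C4, while the methyl-bearing C10 stays a mixture that step 10 erases.

Step 8
Reactants: 13 hydroxy ketone
Product: 14 (2R)-2,6-dimethyl-2-(triisopropylsilyloxymethyl)cyclohexanone
Conditions: TIPSOTf, 2,6-lutidine, CH2Cl2, 0 °C
Reagents that add atoms: triisopropylsilyl triflate, CC(C)[Si](C(C)C)(C(C)C)OS(=O)(=O)C(F)(F)F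
Why: O-silylation blocks retro-aldol loss of formaldehyde and installs the bulky group that later shields the β-face.

Step 9
Reactants: 14 ketone
Product: 15 (2S)-2,6-dimethyl-2-(triisopropylsilyloxymethyl)cyclohexanone hydrazone
Conditions: N2H4·H2O, Et3N, EtOH, reflux
Reagents that add atoms: hydrazine, NN
Why: Hydrazone condensation under forcing conditions is the usual answer to 2,2,6-trisubstituted cyclohexanones, and C4 is quaternary so it cannot epimerise.

Step 10
Reactants: 15 hydrazone
Product: 16 {[(1R)-2-iodo-1,3-dimethylcyclohex-2-en-1-yl]methoxy}triisopropylsilane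
Conditions: I2, 1,1,3,3-tetramethylguanidine, Et2O/THF, 0 °C to rt
Reagents that add atoms: iodine, II
Why: The Barton vinyl iodide synthesis proceeds by oxidation to the diazo compound, iodination and loss of N2 and H+, and only C10 carries a removable hydrogen, so the C5=C10 alkene forms unambiguously.

Step 11
Reactants: 16 vinyl iodide; 10 cyclobutenone
Product: 21 (13R)-13-(tert-butyldimethylsilyloxy)-8-ethoxy-19-(triisopropylsilyloxy)-17-norlabda-7,14-dien-6-one (5α-H/9α-H/10β-methyl), via vinyllithium 17 (not isolated), via lithium cyclobutenolate 18 (not isolated), via lithium trienolate 19 (not isolated), via bicyclic lithium dienolate 20 (not isolated)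
Conditions: t-BuLi (2 equiv), Et2O, −78 °C; add 10 in THF, −78 °C, then warm to rt and to 50 °C; aq. NH4Cl
Reagents that add atoms: none
Why: Iodine–lithium exchange gives 17, which adds 1,2 to the strained vinylogous-ester carbonyl of 10 (C5–C6), and cyclobutenolate 18 then undergoes charge-accelerated conrotatory 4π opening of the C6–C9 bond with the oxido group rotating outward and the ring A alkenyl group inward, so trienolate 19 is born coiled for closure. Thermal disrotatory 6π electrocyclisation joins C9 to C10 and closes the six-membered carbocyclic ring B, driven by release of cyclobutene strain and σ-for-π exchange; the closest known reaction type is the two-carbon ring expansion of cyclobutenones by alkenyllithium addition and 4π/6π electrocyclic relay, akin to the alkenylcyclobutenol ring expansions used for quinones. C10: the bulky CH2OTIPS on C4 should sit pseudo-axial on the β-face to avoid A(1,2) strain with the C6 substituent and shield that face, so C9 bonds to the α-face and the C20 methyl swings β, cis to C19. C9: addition anti to the side chain places oxygen and side chain cis in 18, so the side chain rotates inward and disrotation sets it cis to C20 (9α-H); both ring epimers of 10 converge because C6 and C9 are planar in 19, and any 9-epimer is corrected at ketone 24. C5: dienolate 20 is protonated from the open α-face, which is also the thermodynamic trans-decalin outcome since C5 stays epimerisable beside the C6 carbonyl. The step needs 1,2- over 1,4-addition and no enolisation, which the hard organolithium, the donor-deactivated β-carbon C8 and the antiaromatic character of a cyclobutenone enolate should secure.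

Step 12
Reactants: 21 vinylogous ester
Product: 23 (13R)-13-(tert-butyldimethylsilyloxy)-19-(triisopropylsilyloxy)-17-norlabda-6,14-dien-8-one, via allylic alcohol 22 (not isolated)
Conditions: DIBAL-H, CH2Cl2, −78 °C; then 1 M HCl, THF, 0 °C
Reagents that add atoms: water, O
Why: In the Stork–Danheiser transposition, 1,2-hydride addition followed by acid-induced loss of water and hydrolysis of the ethoxy-dienyl cation moves the carbonyl from C6 to C8 without touching a stereocentre.

Step 13
Reactants: 23 enone
Product: 24 (13R)-13-(tert-butyldimethylsilyloxy)-19-(triisopropylsilyloxy)-17-norlabd-14-en-8-one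
Conditions: [(Ph3P)CuH]6, toluene, H2O (trace), rt; then NaOMe (cat.), MeOH, rt
Reagents that add atoms: none
Why: Copper hydride conjugate reduction is selective for the enone over the isolated vinyl group, and catalytic methoxide then equilibrates C9 beside the ketone to the equatorial side chain (9α-H).

Step 14
Reactants: 24 ketone
Product: 25 (13R)-13-(tert-butyldimethylsilyloxy)-19-(triisopropylsilyloxy)labda-8(17),14-diene
Conditions: Ph3PCH3Br, KOt-Bu, toluene/THF, rt to 60 °C
Reagents that add atoms: methyltriphenylphosphonium bromide, C[P+](c1ccccc1)(c1ccccc1)c1ccccc1.[Br-]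
Why: Wittig methylenation with the small non-stabilised ylide should reach the hindered C8 ketone, and C9 is already in its thermodynamic configuration, so the basic medium cannot scramble it.

Step 15
Reactants: 25 bis-silyl ether
Product: 26 (13R)-labda-8(17),14-diene-13,19-diol
Conditions: TBAF (excess), THF, 60 °C
Reagents that add atoms: none
Why: Fluoride-induced desilylation removes both silyl groups in one operation under non-acidic conditions that the tertiary allylic alcohol tolerates.

Step 16
Reactants: 26 diol; 27 tigloyl chloride, (E)-2-methylbut-2-enoyl chloride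
Product: 28 (13R)-13-hydroxylabda-8(17),14-dien-19-yl (E)-2-methylbut-2-enoate (target)
Conditions: pyridine, DMAP (cat.), CH2Cl2, 0 °C to rt
Reagents that add atoms: none
Why: DMAP-catalysed acylation should take the primary C19 hydroxyl and leave the tertiary allylic C13 hydroxyl, and the (E)-tiglate is the thermodynamic geometry, so it is retained.

Compound list
1 | (R)-(−)-linalool | C=C[C@](C)(O)CCC=C(C)C | starting material
2 | (3R)-3-(tert-butyldimethylsilyloxy)-3,7-dimethylocta-1,6-diene | C=C[C@](C)(O[Si](C)(C)C(C)(C)C)CCC=C(C)C | intermediate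
3 | secondary ozonide of 2 (1,2,4-trioxolane) | C=C[C@](C)(O[Si](C)(C)C(C)(C)C)CCC1OOC(C)(C)O1 | intermediate
4 | (4R)-4-(tert-butyldimethylsilyloxy)-4-methylhex-5-enal | C=C[C@](C)(O[Si](C)(C)C(C)(C)C)CCC=O | intermediate
5 | (4R)-4-(tert-butyldimethylsilyloxy)-4-methylhex-5-enoic acid | C=C[C@](C)(O[Si](C)(C)C(C)(C)C)CCC(=O)O | intermediate
6 | ethyl carbonic mixed anhydride of 5 | C=C[C@](C)(O[Si](C)(C)C(C)(C)C)CCC(=O)OC(=O)OCC | intermediate
7 | (5R)-1-diazo-5-(tert-butyldimethylsilyloxy)-5-methylhept-6-en-2-one | C=C[C@](C)(O[Si](C)(C)C(C)(C)C)CCC(=O)C=[N+]=[N-] | intermediate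
8 | ethoxyacetylene | C#COCC | starting material
9 | (5R)-5-(tert-butyldimethylsilyloxy)-5-methylhepta-1,6-dien-1-one (alkylketene) | C=C[C@](C)(O[Si](C)(C)C(C)(C)C)CCC=C=O | intermediate
10 | 3-ethoxy-4-[(3R)-3-(tert-butyldimethylsilyloxy)-3-methylpent-4-enyl]cyclobut-2-en-1-one, ring C4 epimers | C=C[C@](C)(O[Si](C)(C)C(C)(C)C)CCC1C(=O)C=C1OCC | intermediate
11 | 2,6-dimethylcyclohexanone | CC1CCCC(C)C1=O | starting material
12 | 2,6-dimethyl-1-(trimethylsilyloxy)cyclohexene | CC1CCCC(C)=C1O[Si](C)(C)C | intermediate
13 | (2R)-2-(hydroxymethyl)-2,6-dimethylcyclohexanone | O=C1[C@@](C)(CO)CCCC1C | intermediate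
14 | (2R)-2,6-dimethyl-2-(triisopropylsilyloxymethyl)cyclohexanone | O=C1[C@@](C)(CO[Si](C(C)C)(C(C)C)C(C)C)CCCC1C | intermediate
15 | hydrazone of 14 (2S) | NN=C1[C@@](C)(CO[Si](C(C)C)(C(C)C)C(C)C)CCCC1C | intermediate
16 | {[(1R)-2-iodo-1,3-dimethylcyclohex-2-en-1-yl]methoxy}triisopropylsilane | CC1=C(I)[C@@](C)(CO[Si](C(C)C)(C(C)C)C(C)C)CCC1 | intermediate
17 | ring A C5 vinyllithium | CC1=C([Li])[C@@](C)(CO[Si](C(C)C)(C(C)C)C(C)C)CCC1 | intermediate
18 | lithium 1-(ring A alkenyl)-3-ethoxy-4-alkylcyclobut-2-en-1-olate | C=C[C@](C)(O[Si](C)(C)C(C)(C)C)CCC1C(OCC)=CC1([O-])C1=C(C)CCC[C@]1(C)CO[Si](C(C)C)(C(C)C)C(C)C.[Li+] | intermediate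
19 | lithium trienolate C10=C5–C6(O−)=C7–C8(OEt)=C9, ring A cis to C8, side chain cis to C7 | C=C[C@](C)(O[Si](C)(C)C(C)(C)C)CC/C=C(OCC)\C=C([O-])/C1=C(C)CCC[C@]1(C)CO[Si](C(C)C)(C(C)C)C(C)C.[Li+] | intermediate
20 | bicyclic lithium dienolate C5=C6(O−)–C7=C8(OEt) | C=C[C@](C)(O[Si](C)(C)C(C)(C)C)CC[C@H]1C(OCC)=CC([O-])=C2[C@@](C)(CO[Si](C(C)C)(C(C)C)C(C)C)CCC[C@]12C.[Li+] | intermediate
21 | (13R)-13-(TBSO)-8-ethoxy-19-(TIPSO)-17-norlabda-7,14-dien-6-one, trans-decalin | C=C[C@](C)(O[Si](C)(C)C(C)(C)C)CC[C@H]1C(OCC)=CC(=O)[C@H]2[C@@](C)(CO[Si](C(C)C)(C(C)C)C(C)C)CCC[C@]12C | intermediate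
22 | 6-hydroxy-8-ethoxy-7-ene (allylic alcohol, C6 unassigned) | C=C[C@](C)(O[Si](C)(C)C(C)(C)C)CC[C@H]1C(OCC)=CC(O)[C@H]2[C@@](C)(CO[Si](C(C)C)(C(C)C)C(C)C)CCC[C@]12C | intermediate
23 | (13R)-13-(TBSO)-19-(TIPSO)-17-norlabda-6,14-dien-8-one | C=C[C@](C)(O[Si](C)(C)C(C)(C)C)CC[C@H]1C(=O)C=C[C@H]2[C@@](C)(CO[Si](C(C)C)(C(C)C)C(C)C)CCC[C@]12C | intermediate
24 | (13R)-13-(TBSO)-19-(TIPSO)-17-norlabd-14-en-8-one | C=C[C@](C)(O[Si](C)(C)C(C)(C)C)CC[C@H]1C(=O)CC[C@H]2[C@@](C)(CO[Si](C(C)C)(C(C)C)C(C)C)CCC[C@]12C | intermediate
25 | (13R)-13-(TBSO)-19-(TIPSO)labda-8(17),14-diene | C=C[C@](C)(O[Si](C)(C)C(C)(C)C)CC[C@H]1C(=C)CC[C@H]2[C@@](C)(CO[Si](C(C)C)(C(C)C)C(C)C)CCC[C@]12C | intermediate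
26 | (13R)-labda-8(17),14-diene-13,19-diol | C=C[C@](C)(O)CC[C@H]1C(=C)CC[C@H]2[C@@](C)(CO)CCC[C@]12C | intermediate
27 | tigloyl chloride | C/C=C(\C)C(=O)Cl | starting material
28 | (13R)-13-hydroxylabda-8(17),14-dien-19-yl tiglate | C=C[C@](C)(O)CC[C@H]1C(=C)CC[C@H]2[C@@](C)(COC(=O)/C(C)=C/C)CCC[C@]12C | target

Total step count: 16. Longest linear sequence: 11 steps (steps 1–5 or steps 6–10, then steps 11–16).

Steps most likely to fail

Step 11. The relay may stall at the open trienolate, because 6π closure onto the fully substituted C10 terminus is slow. Stray proton transfer or oxygen-to-carbon silyl migration in the vinyllithium may also intervene. Facial selectivity at C10 may be poor as well. The fallback sets out from 16 and 10 and comes back at 21. It replaces the anionic relay with a neutral thermal one on an isolated intermediate. After the addition at −78 °C the alkoxide is trapped with TMSCl and the bis-allylic cyclobutenyl trimethylsilyl ether F1 is isolated. Heating F1 in toluene at 110 °C in base-washed glass should bring about 4π opening with the siloxy group outward. 6π closure then gives the bicyclic trimethylsilyl dienol ether F2, from which a C10 epimer can be removed by chromatography. Brief treatment with 1 M HCl in THF at 0 °C releases 21.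

Step 5. The ketene may dimerise or be captured by the pendant vinyl group, and the cyclobutenone may suffer secondary photolysis. The fallback sets out from 7 and comes back at 10, and it generates the same ketene in the dark. A Wolff rearrangement with AgOBz and Et3N in MeOH gives the homologated methyl ester F3. LiOH gives the acid F4. 1-Chloro-N,N,2-trimethylpropenylamine gives the acid chloride F5 under neutral conditions. Slow addition of Et3N to F5 and excess 8 in Et2O then effects dehydrochlorination and the [2+2] capture to 10.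

Step 7. Enantiofacial discrimination may be poor on an all-alkyl tetrasubstituted enol silane, and hydrolysis of the silane may compete. The fallback sets out from 11 and comes back at 13. KHMDS and allyl chloroformate give the allyl enol carbonate F6. Decarboxylative asymmetric allylic alkylation with Pd2(dba)3 and t-Bu-PHOX (antipode chosen accordingly) gives (R)-2-allyl-2,6-dimethylcyclohexanone F7. RhCl3·3H2O in EtOH moves the alkene into conjugation-free internal position to give the propenyl ketone F8. Ozonolysis with Me2S work-up gives the keto aldehyde F9. LiAlH(Ot-Bu)3 at −78 °C then reduces only the aldehyde to give 13.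

Further compounds
F1 | step 11 | cyclobutenyl trimethylsilyl ether of 18 | C=C[C@](C)(O[Si](C)(C)C(C)(C)C)CCC1C(OCC)=CC1(O[Si](C)(C)C)C1=C(C)CCC[C@]1(C)CO[Si](C(C)C)(C(C)C)C(C)C
F2 | step 11 | bicyclic 6-(trimethylsilyloxy)-8-ethoxy-5,7-diene | C=C[C@](C)(O[Si](C)(C)C(C)(C)C)CC[C@H]1C(OCC)=CC(O[Si](C)(C)C)=C2[C@@](C)(CO[Si](C(C)C)(C(C)C)C(C)C)CCC[C@]12C
F3 | step 5 | methyl (5R)-5-(tert-butyldimethylsilyloxy)-5-methylhept-6-enoate | C=C[C@](C)(O[Si](C)(C)C(C)(C)C)CCCC(=O)OC
F4 | step 5 | (5R)-5-(tert-butyldimethylsilyloxy)-5-methylhept-6-enoic acid | C=C[C@](C)(O[Si](C)(C)C(C)(C)C)CCCC(=O)O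
F5 | step 5 | (5R)-5-(tert-butyldimethylsilyloxy)-5-methylhept-6-enoyl chloride | C=C[C@](C)(O[Si](C)(C)C(C)(C)C)CCCC(=O)Cl
F6 | step 7 | allyl 2,6-dimethylcyclohex-1-enyl carbonate | C=CCOC(=O)OC1=C(C)CCCC1C
F7 | step 7 | (R)-2-allyl-2,6-dimethylcyclohexanone | O=C1[C@@](C)(CC=C)CCCC1C
F8 | step 7 | (R)-2,6-dimethyl-2-[(E)-prop-1-enyl]cyclohexanone | O=C1[C@@](C)(/C=C/C)CCCC1C
F9 | step 7 | 1,3-dimethyl-2-oxocyclohexanecarbaldehyde (C1 configured as in 13) | O=C1[C@@](C)(C=O)CCCC1C
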